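**Plan**

- Retrosynthesis (germacrane numbering): remove the C8 angelate and C13, open the 6,12‑lactone and the 4,5‑oxirane, then cut the ring bond C5–C6, the C10=C1 alkene, C9–C10, C7–C11 and, in the side arm, C3–C4.
- Forward: (S)‑malate gives the C6–C9 aldehyde 16; the chain grows by C10/C14 (acetate aldol) and by the C1–C5 iodoalkenyl aldehyde 6 (aldol/E1cB); the ten‑membered ring closes at C5–C6 by Ni/Cr; then oxirane ring, γ‑lactone ring, C13, angelate, deprotection.
- Enabling feature: in the ten‑membered carbocycle C6 is an oxygen‑bearing carbon bonded to C5 of the (Z)‑trisubstituted C4=C5 unit (the C4–C5 oxirane of the target). This (Z)‑allylic carbinol maps onto a C5 alkenyl iodide plus a C6 aldehyde, and its hydroxyl later delivers the oxirane oxygen syn.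
- Stereochemistry: C8 from (S)‑malic acid; C7 by Fráter–Seebach anti‑allylation; C9 by chelation‑controlled Mukaiyama aldol; C6 by Felkin/chelate‑controlled reduction of the macrocyclic enone; C4/C5 by C6–OH‑directed epoxidation; 4Z from syn‑carbocupration, 1(10) geometry from E1cB, angelate geometry from angelic acid.

Key step: step 16

Remarks on the chemistry:
- Locants follow germacrane numbering (C14 = ester carbon on C10, C15 = methyl on C4, C11–C13 = lactone arm); macrocycles are named with these locants.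
- The C11–C12 arm is carried as an allyl group (masked CH2–CHO), so that the lactone can be formed after the hydroxyl‑directed epoxidation without acid.
- Felkin–Anh and 1,3‑induction both oppose the required C6 configuration when C5 adds to the aldehyde, so the carbinol is passed through the enone (steps 17–18), where the same elements favour it.
- Compounds 8 and 17 are taken as commercially available.
- CIP descriptors at C6 and C7 change along the route through priority changes only; the centres themselves are not touched after they are set.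

**Route**

Step 1
Reactants: 1 2-(2-bromoethyl)-1,3-dioxolane; 2 propyne
Product: 5 (Z)-iodoalkenyl dioxolane, via Grignard reagent 3 (not isolated), via alkenylcopper 4 (not isolated)
Conditions: Mg, THF, 25 °C; CuBr·SMe2, Et2O/Me2S, −45 °C; 2, −45 → −20 °C; I2, −50 → 0 °C
Reagents that add atoms: iodine, II
Why: Syn carbocupration of propyne by the alkylcopper places chain and copper cis on the new trisubstituted alkene, and iodinolysis with retention should give the (Z)-iodide.

Step 2
Reactants: 5 (Z)-iodoalkenyl dioxolane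
Product: 6 (4Z)-5-iodo-4-methylpent-4-enal
Conditions: 1 M aq HCl, THF, 25 °C
Reagents that add atoms: water, O
Why: Acid-catalysed acetal hydrolysis, to which the alkenyl iodide is inert.

Step 3
Reactants: 7 diethyl (S)-malate; 8 allyl bromide
Product: 10 diethyl (2S,3R)-3-allylmalate, via dilithium enolate 9 (not isolated)
Conditions: LDA (2.2 equiv), THF, −78 → −20 °C; 8, −78 → −5 °C; aq NH4Cl
Reagents that add atoms: none
Why: Fráter–Seebach alkylation, in which the chelated alkoxide–enolate is allylated anti to the alkoxide oxygen and so sets C7 relative to the malate-derived C8.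

Step 4
Reactants: 10 diethyl (2S,3R)-3-allylmalate
Product: 11 diol ester
Conditions: BH3·SMe2, NaBH4 (5 mol%), THF, 0 → 25 °C; MeOH
Reagents that add atoms: none
Why: Hydroxyl-directed borane reduction (borohydride-catalysed) reduces only the ester next to the free hydroxyl via a cyclic alkoxyborane and leaves the C6 ester.

Step 5
Reactants: 11 diol ester
Product: 12 p-methoxybenzylidene acetal ester
Conditions: 4-MeOC6H4CH(OMe)2, PPTS (cat.), CH2Cl2, 25 °C
Reagents that add atoms: 4-methoxybenzaldehyde dimethyl acetal, COC(OC)c1ccc(OC)cc1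
Why: Acid-catalysed transacetalisation of the 1,2-diol to the dioxolane (both acetal epimers, of no consequence) should outrun lactonisation of the hydroxy ester.

Step 6
Reactants: 12 p-methoxybenzylidene acetal ester
Product: 13 primary alcohol
Conditions: LiAlH4, THF, 0 °C
Reagents that add atoms: none
Why: Hydride reduction of the ester, to which the acetal and the terminal alkene are inert.

Step 7
Reactants: 13 primary alcohol
Product: 14 C6 silyl ether
Conditions: TBSCl, imidazole, DMF, 25 °C
Reagents that add atoms: tert-butyldimethylsilyl chloride, CC(C)(C)[Si](C)(C)Cl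
Why: Standard silylation of a primary alcohol.

Step 8
Reactants: 14 C6 silyl ether
Product: 15 C8 PMB ether C9 alcohol
Conditions: DIBAL-H (3 equiv), CH2Cl2, −78 → 0 °C; Rochelle salt
Reagents that add atoms: none
Why: Regioselective reductive opening of the p-methoxybenzylidene acetal: aluminium binds the less hindered primary oxygen, so hydride delivery leaves the PMB group on the secondary C8 oxygen.

Step 9
Reactants: 15 C8 PMB ether C9 alcohol
Product: 16 C9 aldehyde
Conditions: Dess–Martin periodinane, NaHCO3, CH2Cl2, 0 → 25 °C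
Reagents that add atoms: none
Why: Dess–Martin oxidation under buffered conditions that should not epimerise the α-alkoxy aldehyde.

Step 10
Reactants: 16 C9 aldehyde; 17 1-(tert-butyldimethylsilyloxy)-1-methoxyethene
Product: 18 β-hydroxy ester
Conditions: MgBr2·OEt2 (3 equiv), CH2Cl2, −78 → −30 °C; aqueous work-up
Reagents that add atoms: none
Why: Chelation-controlled Mukaiyama aldol addition: magnesium bridges the aldehyde and the C8 PMB-ether oxygens and the ketene acetal attacks the face away from C7, which should give the 8,9-syn (9S) carbinol.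

Step 11
Reactants: 18 β-hydroxy ester
Product: 19 bis-silyl ether ester
Conditions: TBSOTf, 2,6-lutidine, CH2Cl2, −78 → 0 °C
Reagents that add atoms: tert-butyldimethylsilyl triflate, CC(C)(C)[Si](C)(C)OS(=O)(=O)C(F)(F)F
Why: Silyl triflate silylation of a hindered secondary alcohol.

Step 12
Reactants: 19 bis-silyl ether ester; 6 (4Z)-5-iodo-4-methylpent-4-enal
Product: 21 aldol adduct (diastereomers at C10 and C1), via lithium enolate 20 (not isolated)
Conditions: LDA (1.1 equiv), THF, −78 °C; 6, −78 °C; aq NH4Cl at −78 °C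
Reagents that add atoms: none
Why: Lithium ester-enolate aldol addition at −78 °C, where β-elimination of the C9 silyloxy group is slow; the two new centres are removed in step 13, so the mixture is used.

Step 13
Reactants: 21 aldol adduct
Product: 23 (2E,6Z)-dienoate, via mesylate 22 (not isolated)
Conditions: MsCl, Et3N, CH2Cl2, 0 °C; then DBU, 0 → 25 °C
Reagents that add atoms: none
Why: Mesylation and E1cB elimination, which for 2-alkylidene esters gives the isomer with the ester trans to the β-chain (C9 and C2 cis); a minor Z isomer would be removed by chromatography.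

Step 14
Reactants: 23 (2E,6Z)-dienoate
Product: 24 C6 primary alcohol
Conditions: HF·pyridine, pyridine, THF, 0 °C
Reagents that add atoms: none
Why: Buffered fluoride desilylation cleaves the primary silyl ether much faster than the hindered secondary allylic one at C9.

Step 15
Reactants: 24 C6 primary alcohol
Product: 25 seco-aldehyde
Conditions: Dess–Martin periodinane, NaHCO3, CH2Cl2, 0 °C
Reagents that add atoms: none
Why: Dess–Martin oxidation under buffered conditions that avoid epimerisation at C7 and β-elimination of the C8 ether.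

Step 16
Reactants: 25 seco-aldehyde
Product: 27 macrocyclic dienol (C6 epimers), via alkenylchromium 26 (not isolated)
Conditions: CrCl2 (10 equiv), NiCl2 (0.1 equiv), DMSO, 25 °C, syringe-pump addition of 25 to 3 mM; aqueous work-up
Reagents that add atoms: none
Why: Nozaki–Hiyama–Kishi reaction: Ni(0) inserts into the C5–I bond with retention, transmetalation gives alkenylchromium(III) 26, and this weakly basic, aldehyde-selective nucleophile adds to the C6 aldehyde to form C5–C6, the closest known reaction type being the Ni/Cr macrocyclisation of ω-formyl alkenyl iodides to cyclic allylic alcohols. The ten-membered carbocycle closes by intramolecular 1,2-addition to the exocyclic carbonyl (10-exo-trig). The new C6 centre forms under substrate control, and Felkin–Anh induction from C7 and 1,3-induction from the C8 ether both point to the 6R alcohol, the epimer of the one needed, so no facial selectivity is asked here and both epimers go on to ketone 28, where the same elements favour the right isomer. What the step must deliver is chemoselectivity (only the C–I bond is activated; enoate, terminal alkene and ethers are spectators), retention of the 4Z geometry, and cyclisation in preference to oligomerisation. The last is secured by high dilution and by the substrate: the cis C10=C1 and cis C4=C5 units and the branched C7–C9 segment fold the chain so that C5 and C6 lie close.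

Step 17
Reactants: 27 macrocyclic dienol (C6 epimers)
Product: 28 macrocyclic (Z)-enone
Conditions: Dess–Martin periodinane, NaHCO3, CH2Cl2, 0 °C
Reagents that add atoms: none
Why: Dess–Martin oxidation of the allylic alcohol converges both C6 epimers on one enone under buffered conditions that should prevent β-elimination of the C8 ether.

Step 18
Reactants: 28 macrocyclic (Z)-enone
Product: 29 (6S)-dienol
Conditions: Zn(BH4)2, Et2O, −30 °C
Reagents that add atoms: none
Why: 1,2-Reduction of the enone by zinc borohydride, in which Felkin–Anh control from C7 is reinforced by zinc chelation between the ketone and the C8 ether oxygen, should give the alcohol with C6–O syn to C8–O (6S here, 6R after epoxidation).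

Step 19
Reactants: 29 (6S)-dienol
Product: 30 epoxy alcohol
Conditions: VO(acac)2 (5 mol%), t-BuOOH, CH2Cl2, 0 °C
Reagents that add atoms: tert-butyl hydroperoxide, CC(C)(C)OO
Why: Vanadium-catalysed hydroxyl-directed epoxidation of the (Z)-allylic alcohol: allylic 1,3-strain with the cis C3 substituent holds H6 in the alkene plane, so oxygen is delivered threo to give the 4R,5S oxirane, while the electron-poor enoate and the remote terminal alkene stay untouched.

Step 20
Reactants: 30 epoxy alcohol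
Product: 32 lactol (C12 epimers), via triol 31 (not isolated)
Conditions: OsO4 (2 mol%), NMO, acetone/H2O, 0 °C; then NaIO4, THF/pH 7 buffer
Reagents that add atoms: N-methylmorpholine N-oxide, C[N+]1([O-])CCOCC1
Why: Johnson–Lemieux sequence: osmium tetroxide dihydroxylates the monosubstituted alkene far faster than the trisubstituted enoate, periodate cleaves the diol, and the C12 aldehyde is trapped by the C6 hydroxyl as the five-membered lactol.

Step 21
Reactants: 32 lactol
Product: 33 γ-lactone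
Conditions: TPAP (5 mol%), NMO, 4 Å MS, CH2Cl2, 25 °C
Reagents that add atoms: none
Why: Ley–Griffith oxidation of the lactol to the lactone under neutral conditions tolerated by the epoxide and the PMB ether.

Step 22
Reactants: 33 γ-lactone
Product: 37 α-methylene lactone, via lithium enolate 34 (not isolated), via Mannich base 35 (not isolated), via ammonium iodide 36 (not isolated)
Conditions: LiHMDS (1.1 equiv), THF, −78 °C; Me2N=CH2 I, −78 → 0 °C; MeI, MeOH, 25 °C; aq NaHCO3, CH2Cl2
Reagents that add atoms: Eschenmoser's salt, C=[N+](C)C.[I-]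
Why: Eschenmoser α-methylenation: the lactone α-CH2 (the most acidic C–H present) is deprotonated, the enolate undergoes Mannich reaction with the iminium salt, and quaternisation followed by mild-base elimination gives the exocyclic alkene.

Step 23
Reactants: 37 α-methylene lactone
Product: 38 C8 alcohol
Conditions: DDQ, CH2Cl2/pH 7 buffer (10:1), 0 °C
Reagents that add atoms: none
Why: Oxidative PMB cleavage by DDQ under buffered conditions that spare the epoxide, the silyl ether and the enoates.

Step 24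
Reactants: 38 C8 alcohol; 39 angelic acid
Product: 41 C8 angelate, via mixed anhydride 40 (not isolated)
Conditions: 39, 2,4,6-trichlorobenzoyl chloride, Et3N, toluene, 25 °C; then 38, toluene, 75 °C
Reagents that add atoms: none
Why: Yamaguchi-type mixed-anhydride esterification without nucleophilic catalyst, a method that acylates hindered secondary alcohols with angelic acid without isomerisation to the tiglate.

Step 25
Reactants: 41 C8 angelate
Product: 42 CNP0251641.1
Conditions: HF·pyridine, pyridine, THF, 0 → 25 °C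
Reagents that add atoms: none
Why: Pyridine-buffered fluoride desilylation, acidic enough to suppress O8→O9 acyl migration and mild enough for the epoxide and the α-methylene lactone.

**Compound list**

1 | 2-(2-bromoethyl)-1,3-dioxolane | BrCCC1OCCO1 | starting material
2 | propyne | CC#C | starting material
3 | [2-(1,3-dioxolan-2-yl)ethyl]magnesium bromide | Br[Mg]CCC1OCCO1 | intermediate
4 | [(1Z)-4-(1,3-dioxolan-2-yl)-2-methylbut-1-en-1-yl]copper | O1CCOC1CC/C(C)=C\[Cu] | intermediate
5 | 2-[(3Z)-4-iodo-3-methylbut-3-en-1-yl]-1,3-dioxolane | O1CCOC1CC/C(C)=C\I | intermediate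
6 | (4Z)-5-iodo-4-methylpent-4-enal | O=CCC/C(C)=C\I | intermediate
7 | diethyl (2S)-2-hydroxybutanedioate (diethyl (S)-malate) | CCOC(=O)C[C@H](O)C(=O)OCC | starting material
8 | 3-bromoprop-1-ene (allyl bromide) | C=CCBr | starting material
9 | dilithium alkoxide–enolate of 7 | CCOC(=O)[C@@H]([O-])C=C([O-])OCC.[Li+].[Li+] | intermediate
10 | diethyl (2S,3R)-2-hydroxy-3-(prop-2-en-1-yl)butanedioate | CCOC(=O)[C@H](CC=C)[C@H](O)C(=O)OCC | intermediate
11 | ethyl (2R,3S)-3,4-dihydroxy-2-(prop-2-en-1-yl)butanoate | CCOC(=O)[C@H](CC=C)[C@H](O)CO | intermediate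
12 | ethyl (2R)-2-[(4S)-2-(4-methoxyphenyl)-1,3-dioxolan-4-yl]pent-4-enoate (both acetal epimers) | CCOC(=O)[C@H](CC=C)[C@H]1COC(c2ccc(OC)cc2)O1 | intermediate
13 | (2S)-2-[(4S)-2-(4-methoxyphenyl)-1,3-dioxolan-4-yl]pent-4-en-1-ol | OC[C@H](CC=C)[C@H]1COC(c2ccc(OC)cc2)O1 | intermediate
14 | tert-butyl({(2S)-2-[(4S)-2-(4-methoxyphenyl)-1,3-dioxolan-4-yl]pent-4-en-1-yl}oxy)dimethylsilane | CC(C)(C)[Si](C)(C)OC[C@H](CC=C)[C@H]1COC(c2ccc(OC)cc2)O1 | intermediate
15 | (2S,3S)-3-{[(tert-butyldimethylsilyl)oxy]methyl}-2-[(4-methoxyphenyl)methoxy]hex-5-en-1-ol | CC(C)(C)[Si](C)(C)OC[C@H](CC=C)[C@H](OCc1ccc(OC)cc1)CO | intermediate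
16 | (2S,3S)-3-{[(tert-butyldimethylsilyl)oxy]methyl}-2-[(4-methoxyphenyl)methoxy]hex-5-enal | CC(C)(C)[Si](C)(C)OC[C@H](CC=C)[C@H](OCc1ccc(OC)cc1)C=O | intermediate
17 | tert-butyl[(1-methoxyethenyl)oxy]dimethylsilane | C=C(OC)O[Si](C)(C)C(C)(C)C | starting material
18 | methyl (3S,4S,5S)-5-{[(tert-butyldimethylsilyl)oxy]methyl}-3-hydroxy-4-[(4-methoxyphenyl)methoxy]oct-7-enoate | CC(C)(C)[Si](C)(C)OC[C@H](CC=C)[C@H](OCc1ccc(OC)cc1)[C@@H](O)CC(=O)OC | intermediate
19 | methyl (3S,4S,5S)-3-[(tert-butyldimethylsilyl)oxy]-5-{[(tert-butyldimethylsilyl)oxy]methyl}-4-[(4-methoxyphenyl)methoxy]oct-7-enoate | CC(C)(C)[Si](C)(C)OC[C@H](CC=C)[C@H](OCc1ccc(OC)cc1)[C@@H](O[Si](C)(C)C(C)(C)C)CC(=O)OC | intermediate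
20 | lithium enolate of 19 | CC(C)(C)[Si](C)(C)OC[C@H](CC=C)[C@H](OCc1ccc(OC)cc1)[C@@H](O[Si](C)(C)C(C)(C)C)C=C([O-])OC.[Li+] | intermediate
21 | methyl (6Z)-2-[(1S,2S,3S)-1-[(tert-butyldimethylsilyl)oxy]-3-{[(tert-butyldimethylsilyl)oxy]methyl}-2-[(4-methoxyphenyl)methoxy]hex-5-en-1-yl]-3-hydroxy-7-iodo-6-methylhept-6-enoate (C2/C3 diastereomers) | CC(C)(C)[Si](C)(C)OC[C@H](CC=C)[C@H](OCc1ccc(OC)cc1)[C@@H](O[Si](C)(C)C(C)(C)C)C(C(=O)OC)C(O)CC/C(C)=C\I | intermediate
22 | 3-O-methanesulfonate of 21 | CC(C)(C)[Si](C)(C)OC[C@H](CC=C)[C@H](OCc1ccc(OC)cc1)[C@@H](O[Si](C)(C)C(C)(C)C)C(C(=O)OC)C(OS(C)(=O)=O)CC/C(C)=C\I | intermediate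
23 | methyl (2E,6Z)-2-[(1S,2S,3S)-1-[(tert-butyldimethylsilyl)oxy]-3-{[(tert-butyldimethylsilyl)oxy]methyl}-2-[(4-methoxyphenyl)methoxy]hex-5-en-1-yl]-7-iodo-6-methylhepta-2,6-dienoate | CC(C)(C)[Si](C)(C)OC[C@H](CC=C)[C@H](OCc1ccc(OC)cc1)[C@@H](O[Si](C)(C)C(C)(C)C)/C(C(=O)OC)=C\CC/C(C)=C\I | intermediate
24 | methyl (2E,6Z)-2-[(1S,2S,3S)-1-[(tert-butyldimethylsilyl)oxy]-3-(hydroxymethyl)-2-[(4-methoxyphenyl)methoxy]hex-5-en-1-yl]-7-iodo-6-methylhepta-2,6-dienoate | OC[C@H](CC=C)[C@H](OCc1ccc(OC)cc1)[C@@H](O[Si](C)(C)C(C)(C)C)/C(C(=O)OC)=C\CC/C(C)=C\I | intermediate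
25 | methyl (2E,6Z)-2-[(1S,2S,3R)-1-[(tert-butyldimethylsilyl)oxy]-3-formyl-2-[(4-methoxyphenyl)methoxy]hex-5-en-1-yl]-7-iodo-6-methylhepta-2,6-dienoate | O=C[C@H](CC=C)[C@H](OCc1ccc(OC)cc1)[C@@H](O[Si](C)(C)C(C)(C)C)/C(C(=O)OC)=C\CC/C(C)=C\I | intermediate
26 | alkenylchromium(III) dichloride from 25 (CrCl2 in place of I at C5) | O=C[C@H](CC=C)[C@H](OCc1ccc(OC)cc1)[C@@H](O[Si](C)(C)C(C)(C)C)/C(C(=O)OC)=C\CC/C(C)=C\[Cr](Cl)Cl | intermediate
27 | methyl (1(10)E,4Z,7S,8S,9S)-7-allyl-9-[(tert-butyldimethylsilyl)oxy]-6-hydroxy-8-[(4-methoxybenzyl)oxy]-4-methylcyclodeca-1(10),4-diene-10-carboxylate, 6R/6S mixture | C1/C(C)=C\C(O)[C@H](CC=C)[C@H](OCc2ccc(OC)cc2)[C@@H](O[Si](C)(C)C(C)(C)C)/C(C(=O)OC)=C\C1 | intermediate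
28 | methyl (1(10)E,4Z,7R,8S,9S)-7-allyl-9-[(tert-butyldimethylsilyl)oxy]-8-[(4-methoxybenzyl)oxy]-4-methyl-6-oxocyclodeca-1(10),4-diene-10-carboxylate | C1/C(C)=C\C(=O)[C@H](CC=C)[C@H](OCc2ccc(OC)cc2)[C@@H](O[Si](C)(C)C(C)(C)C)/C(C(=O)OC)=C\C1 | intermediate
29 | methyl (1(10)E,4Z,6S,7S,8S,9S)-7-allyl-9-[(tert-butyldimethylsilyl)oxy]-6-hydroxy-8-[(4-methoxybenzyl)oxy]-4-methylcyclodeca-1(10),4-diene-10-carboxylate | C1/C(C)=C\[C@H](O)[C@H](CC=C)[C@H](OCc2ccc(OC)cc2)[C@@H](O[Si](C)(C)C(C)(C)C)/C(C(=O)OC)=C\C1 | intermediate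
30 | methyl (1(10)E,4R,5S,6R,7S,8S,9S)-7-allyl-9-[(tert-butyldimethylsilyl)oxy]-4,5-epoxy-6-hydroxy-8-[(4-methoxybenzyl)oxy]-4-methylcyclodec-1(10)-ene-10-carboxylate | O[C@@H]2[C@H](CC=C)[C@H](OCc3ccc(OC)cc3)[C@@H](O[Si](C)(C)C(C)(C)C)/C(C(=O)OC)=C\CC[C@@]1(C)O[C@@H]21 | intermediate
31 | triol: 30 with the allyl group converted to 2,3-dihydroxypropyl (both carbinol epimers) | O[C@@H]2[C@H](CC(O)CO)[C@H](OCc3ccc(OC)cc3)[C@@H](O[Si](C)(C)C(C)(C)C)/C(C(=O)OC)=C\CC[C@@]1(C)O[C@@H]21 | intermediate
32 | lactol: C12 hemiacetal closed onto O6, cis-fused at C6/C7 (4R,5S,6R,7R,8S,9S; C12 epimers); C8 OPMB, C9 OTBS, C10 CO2Me, 4,5-epoxide | C1C(O)O[C@@H]2[C@H]1[C@H](OCc3ccc(OC)cc3)[C@@H](O[Si](C)(C)C(C)(C)C)/C(C(=O)OC)=C\CC[C@@]1(C)O[C@@H]21 | intermediate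
33 | 6,12-γ-lactone (4R,5S,6R,7R,8S,9S), C11 = CH2; C8 OPMB, C9 OTBS, C10 CO2Me, 4,5-epoxide | C1C(=O)O[C@@H]2[C@H]1[C@H](OCc3ccc(OC)cc3)[C@@H](O[Si](C)(C)C(C)(C)C)/C(C(=O)OC)=C\CC[C@@]1(C)O[C@@H]21 | intermediate
34 | lithium enolate of 33 | C1=C([O-])O[C@@H]2[C@H]1[C@H](OCc3ccc(OC)cc3)[C@@H](O[Si](C)(C)C(C)(C)C)/C(C(=O)OC)=C\CC[C@@]1(C)O[C@@H]21.[Li+] | intermediate
35 | 11-[(dimethylamino)methyl] lactone (C11 epimers) | CN(C)CC1C(=O)O[C@@H]2[C@H]1[C@H](OCc3ccc(OC)cc3)[C@@H](O[Si](C)(C)C(C)(C)C)/C(C(=O)OC)=C\CC[C@@]1(C)O[C@@H]21 | intermediate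
36 | trimethylammonium iodide of 35 | C[N+](C)(C)CC1C(=O)O[C@@H]2[C@H]1[C@H](OCc3ccc(OC)cc3)[C@@H](O[Si](C)(C)C(C)(C)C)/C(C(=O)OC)=C\CC[C@@]1(C)O[C@@H]21.[I-] | intermediate
37 | α-methylene-γ-lactone (4R,5S,6R,7R,8S,9S); C8 OPMB, C9 OTBS | C=C1C(=O)O[C@@H]2[C@H]1[C@H](OCc3ccc(OC)cc3)[C@@H](O[Si](C)(C)C(C)(C)C)/C(C(=O)OC)=C\CC[C@@]1(C)O[C@@H]21 | intermediate
38 | α-methylene-γ-lactone (4R,5S,6R,7R,8S,9S); C8 OH, C9 OTBS | C=C1C(=O)O[C@@H]2[C@H]1[C@H](O)[C@@H](O[Si](C)(C)C(C)(C)C)/C(C(=O)OC)=C\CC[C@@]1(C)O[C@@H]21 | intermediate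
39 | angelic acid, (2Z)-2-methylbut-2-enoic acid | C/C=C(/C)C(=O)O | starting material
40 | (2Z)-2-methylbut-2-enoic 2,4,6-trichlorobenzoic anhydride | C/C=C(/C)C(=O)OC(=O)c1c(Cl)cc(Cl)cc1Cl | intermediate
41 | 9-O-tert-butyldimethylsilyl ether of the target (4R,5S,6R,7S,8S,9S by CIP; geometry as in 42) | C=C1C(=O)O[C@@H]2[C@H]1[C@H](OC(=O)/C(C)=C\C)[C@@H](O[Si](C)(C)C(C)(C)C)/C(C(=O)OC)=C\CC[C@@]1(C)O[C@@H]21 | intermediate
42 | CNP0251641.1: methyl (1(10)E,4R,5S,6R,7R,8S,9S)-8-angeloyloxy-4,5-epoxy-9-hydroxy-12-oxo-germacra-1(10),11(13)-dien-6,12-olid-14-oate | C=C1C(=O)O[C@@H]2[C@H]1[C@H](OC(=O)/C(C)=C\C)[C@@H](O)/C(C(=O)OC)=C\CC[C@@]1(C)O[C@@H]21 | target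

**Count and risks**

Total: 25 steps. Longest linear sequence: 23 steps (steps 3–25 from diethyl (S)-malate); aldehyde 6 is made in 2 steps and enters at step 12.

Steps most likely to fail:

1. Step 16. The alkenylchromium may be protonated or may couple intermolecularly faster than the strained ten-membered ring closes, because the rigid enoate and the (Z)-iodoalkene hold the chain ends apart. The fallback closes the ring on a more flexible seco compound in which C10–C1 is still saturated and makes the enoate inside the ring. It sets out from 21: acetylation (Ac2O, pyridine, DMAP) gives the C1 acetate F1, buffered HF·pyridine the primary alcohol F2, Dess–Martin oxidation the aldehyde F3, and the Ni/Cr closure the macrocyclic β-acetoxy ester F4. DBU-induced E1cB loss of acetate then forms C10=C1 within the ring, where the ring-cis alkene (the one required) is the less strained isomer, and the route is rejoined at 27.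

2. Step 18. Hydride may arrive from the wrong face of the macrocyclic enone if the ring conformation overrides Felkin and chelate control, or may add 1,4. The fallback sets the C6 configuration by SN2 inversion instead of by facial selectivity. It sets out from 28, reduced under Luche conditions (NaBH4, CeCl3, MeOH, −78 °C) to the 6R alcohol F5. Mitsunobu reaction (4-nitrobenzoic acid, PPh3, DIAD, toluene, 0 → 25 °C) gives the inverted 4-nitrobenzoate F6, and methanolysis (K2CO3, MeOH, 0 °C) returns to 29.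

3. Step 22. The amide base may deprotonate the γ-positions (C2, C9) of the C14 enoate, or the enolate may attack the epoxide, instead of clean Mannich reaction at C11. The fallback introduces C13 at the aldehyde oxidation level without strong base. It sets out from lactol 32, whose open hydroxy-aldehyde tautomer undergoes amine-catalysed Mannich α-methylenation (aq CH2O, pyrrolidine, propionic acid, i-PrOH, 45 °C) to the α-methylene lactol F7. Oxidation (MnO2, CH2Cl2, or TPAP/NMO) returns to 37.

Further compounds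
F1 | step 16 | 3-O-acetate of 21 | CC(C)(C)[Si](C)(C)OC[C@H](CC=C)[C@H](OCc1ccc(OC)cc1)[C@@H](O[Si](C)(C)C(C)(C)C)C(C(=O)OC)C(OC(C)=O)CC/C(C)=C\I
F2 | step 16 | C6 primary alcohol from F1 | OC[C@H](CC=C)[C@H](OCc1ccc(OC)cc1)[C@@H](O[Si](C)(C)C(C)(C)C)C(C(=O)OC)C(OC(C)=O)CC/C(C)=C\I
F3 | step 16 | C6 aldehyde from F2 | O=C[C@H](CC=C)[C@H](OCc1ccc(OC)cc1)[C@@H](O[Si](C)(C)C(C)(C)C)C(C(=O)OC)C(OC(C)=O)CC/C(C)=C\I
F4 | step 16 | macrocyclic β-acetoxy ester: 27 with C10–H and C1–OAc in place of C10=C1 (diastereomers) | C1/C(C)=C\C(O)[C@H](CC=C)[C@H](OCc2ccc(OC)cc2)[C@@H](O[Si](C)(C)C(C)(C)C)C(C(=O)OC)C(OC(C)=O)C1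
F5 | step 18 | (6R)-epimer of 29 | C1/C(C)=C\[C@@H](O)[C@H](CC=C)[C@H](OCc2ccc(OC)cc2)[C@@H](O[Si](C)(C)C(C)(C)C)/C(C(=O)OC)=C\C1
F6 | step 18 | (6S)-4-nitrobenzoate of 29 | C1/C(C)=C\[C@H](OC(=O)c2ccc([N+](=O)[O-])cc2)[C@H](CC=C)[C@H](OCc2ccc(OC)cc2)[C@@H](O[Si](C)(C)C(C)(C)C)/C(C(=O)OC)=C\C1
F7 | step 22 | α-methylene lactol: 32 with C11=CH2 (C12 epimers) | C=C1C(O)O[C@@H]2[C@H]1[C@H](OCc3ccc(OC)cc3)[C@@H](O[Si](C)(C)C(C)(C)C)/C(C(=O)OC)=C\CC[C@@]1(C)O[C@@H]21
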